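**Retrosynthetic overview**

1. Ring A (the carbocycle) is bought as phloroglucinol and dearomatized last: the C-6 quaternary centre comes from C-prenylation of an acylphloroglucinol polyanion released from a tricyclic lactone.
2. The C-6 alkyl chain is attached before that by sp2–sp3 Negishi coupling of a C-6 aryl iodide with a chiral primary alkylzinc, whose stereocentre comes from (R)-3-hydroxy-γ-butyrolactone (trans-alkylation, Wittig olefination, glycol cleavage).
3. The C-8 3-phenylpropanoic acid arm is carried as lactone ring C; its pyran ring and the benzylic C–C bond form in the key step, a domino Knoevenagel/hetero-Diels–Alder cycloaddition of an ortho-quinone methide with ethyl vinyl ether.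
4. Ring B (the pyranone) comes from Mitsunobu etherification of phloroglucinol with the Fráter–Seebach product of ethyl (R)-3-hydroxybutanoate, then Friedel–Crafts ring closure (C-2 bought, C-3 by equilibration).
5. Order of ring formation: ring A bought, then ring B, then ring C (cycloaddition), then ring C opened and ring A dearomatized.

Assumption: the target is made as the enol tautomer drawn in its SMILES, and the tricyclic lactones are numbered as pyrano[2,3-f]chromenes (ring B: O-1 to C-4; ring A: C-5, C-6; ring C: O-7 to C-10).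

Two centres are not set selectively: the benzylic centre (step 6) and the quaternary C-6 (step 14) each form as roughly 1:1 epimer pairs and are fixed by chromatographic separation. The other three centres come from, or are controlled by, the two bought (R)-hydroxy compounds.

**Route**

Step 1
Reactants: 1 ethyl (R)-3-hydroxybutanoate
Product: 2 ethyl (2R,3R)-3-hydroxy-2-methylbutanoate
Conditions: LiN(i-Pr)2 (2.2 equiv), THF, −50 to −20 °C; MeI, DMPU, −78 to 0 °C; NH4Cl (aq)
Reagents that add atoms: iodomethane (SMILES: CI)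
Why: Fráter–Seebach alkylation: the chelated lithium alkoxide–enolate dianion is methylated on the face anti to the C-3 oxygen substituent, so the bought (3R) centre sets the new (2R) centre (anti:syn about 95:5).

Step 2
Reactants: 2 ethyl (2R,3R)-3-hydroxy-2-methylbutanoate; 3 phloroglucinol (benzene-1,3,5-triol, 3 equiv)
Product: 4 ethyl (2R,3S)-3-(3,5-dihydroxyphenoxy)-2-methylbutanoate
Conditions: PPh3, DIAD, THF, 0 °C to rt
Reagents that add atoms: none
Why: Mitsunobu etherification: the acidic phenol (in excess to stay at the mono-ether) displaces the phosphonium-activated secondary alcohol by SN2 with inversion, converting (3R) into the (3S) aryl ether carbon that becomes C-2 of ring B.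

Step 3
Reactants: 4 ethyl (2R,3S)-3-(3,5-dihydroxyphenoxy)-2-methylbutanoate
Product: 5 (2R,3S)-3-(3,5-dihydroxyphenoxy)-2-methylbutanoic acid
Conditions: LiOH, THF/H2O, 0 °C to rt; HCl (aq)
Reagents that add atoms: lithium hydroxide (SMILES: [Li+].[OH-])
Why: Ester saponification at low temperature unmasks the acid for ring closure without disturbing the aryl ether stereocentre.

Step 4
Reactants: 5 (2R,3S)-3-(3,5-dihydroxyphenoxy)-2-methylbutanoic acid
Product: 7 (2S,3S)-5,7-dihydroxy-2,3-dimethylchroman-4-one, via cis-chromanone 6 (not isolated)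
Conditions: P2O5/CH3SO3H (Eaton's reagent), 40 °C; then Et3N, MeOH, rt
Reagents that add atoms: none
Why: Intramolecular Friedel–Crafts acylation at either of the two equivalent positions ortho to the ether oxygen closes ring B with C-2 untouched, and amine-mediated enolization then equilibrates C-3 to the more stable trans isomer with both methyl groups pseudo-equatorial, so C-3 is set by C-2.

Step 5
Reactants: 7 (2S,3S)-5,7-dihydroxy-2,3-dimethylchroman-4-one
Product: 8 (2S,3S)-5,7-dihydroxy-6-iodo-2,3-dimethylchroman-4-one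
Conditions: I2 (1.0 equiv), NaHCO3, THF/H2O, 0 °C
Reagents that add atoms: iodine (SMILES: II)
Why: Electrophilic aromatic iodination under phenoxide-forming conditions goes to C-6, the carbon flanked by both hydroxyl groups (the resorcinol 2-position pattern), which blocks C-6 and installs the handle for the later cross-coupling.

Step 6
Reactants: 8 (2S,3S)-5,7-dihydroxy-6-iodo-2,3-dimethylchroman-4-one; 9 benzaldehyde; 10 ethyl vinyl ether (ethoxyethene, 15 equiv)
Product: 12 (2S,3S)-8-ethoxy-5-hydroxy-6-iodo-2,3-dimethyl-10-phenyl-2,3,9,10-tetrahydro-4H,8H-pyrano[2,3-f]chromen-4-one (mixture of C-8/C-10 stereoisomers), via ortho-quinone methide 11 (not isolated)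
Conditions: ethylenediammonium diacetate (0.3 equiv), MeCN, 80 °C, sealed tube
Reagents that add atoms: none
Why: Domino Knoevenagel/hetero-Diels–Alder reaction: condensation at C-8, the only free ring carbon, gives the ortho-quinone methide with loss of water, and its inverse-electron-demand [4+2] cycloaddition with the enol ether closes ring C and forms the benzylic C–C bond with the oxygen-bearing carbon next to O-7, while the distant C-2/C-3 centres give little facial bias so both C-10 configurations arise.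

Step 7
Reactants: 12 (2S,3S)-8-ethoxy-5-hydroxy-6-iodo-2,3-dimethyl-10-phenyl-2,3,9,10-tetrahydro-4H,8H-pyrano[2,3-f]chromen-4-one
Product: 13 (2S,3S,10R)-5-hydroxy-6-iodo-2,3-dimethyl-10-phenyl-2,3,9,10-tetrahydro-4H,8H-pyrano[2,3-f]chromene-4,8-dione
Conditions: CrO3, H2SO4, H2O, acetone, 0 °C; chromatography
Reagents that add atoms: water (SMILES: O)
Why: Jones oxidation hydrolyses the cyclic acetal and oxidizes the lactol to the lactone, which removes the acetal stereocentre so that only two C-10 epimers remain, and the (10R) lactone is isolated from its (10S) epimer by chromatography.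

Step 8
Reactants: 14 (R)-4-hydroxydihydrofuran-2(3H)-one; 15 4-iodo-2-methylbut-1-ene
Product: 16 (3R,4R)-4-hydroxy-3-(3-methylbut-3-en-1-yl)dihydrofuran-2(3H)-one
Conditions: LiN(i-Pr)2 (2.2 equiv), THF, −78 to −40 °C; then 15, DMPU, −40 to −20 °C; NH4Cl (aq)
Reagents that add atoms: none
Why: Alkylation of the lactone alkoxide–enolate dianion (Fráter–Seebach type) takes place trans to the C-4 alkoxide, so the bought (4R) centre sets the new (3R) centre (trans:cis above 95:5).

Step 9
Reactants: 16 (3R,4R)-4-hydroxy-3-(3-methylbut-3-en-1-yl)dihydrofuran-2(3H)-one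
Product: 17 (3R,4R)-3-(3-methylbut-3-en-1-yl)tetrahydrofuran-2,4-diol (lactol, both anomers)
Conditions: i-Bu2AlH (2.5 equiv), CH2Cl2, −78 °C; KNaC4H4O6 (aq)
Reagents that add atoms: none
Why: Partial reduction of the lactone by i-Bu2AlH at −78 °C stops at the lactol, the masked aldehyde needed for the olefination.

Step 10
Reactants: 17 (3R,4R)-3-(3-methylbut-3-en-1-yl)tetrahydrofuran-2,4-diol
Product: 18 (2R,3S)-5-methyl-3-(3-methylbut-3-en-1-yl)hex-4-ene-1,2-diol
Conditions: i-PrPPh3I, n-BuLi, THF, 0 °C; then 17, 0 °C to rt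
Reagents that add atoms: isopropyltriphenylphosphonium iodide (SMILES: CC(C)[P+](c1ccccc1)(c1ccccc1)c1ccccc1.[I-])
Why: Wittig olefination of the lactol through its open hydroxy aldehyde form with the unstabilized isopropylidene ylide builds the isobutenyl group and leaves the adjacent stereocentre unchanged.

Step 11
Reactants: 18 (2R,3S)-5-methyl-3-(3-methylbut-3-en-1-yl)hex-4-ene-1,2-diol
Product: 20 (S)-5-methyl-2-(2-methylprop-1-en-1-yl)hex-5-en-1-ol, via aldehyde 19 (not isolated)
Conditions: NaIO4, THF/pH 7 buffer, 0 °C; then NaBH4, MeOH, 0 °C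
Reagents that add atoms: none
Why: Glycol cleavage by NaIO4 excises the carbon that carried the controlling hydroxyl group, and the epimerizable β,γ-unsaturated aldehyde is reduced in the same flask by NaBH4 to the primary alcohol before it can racemize or conjugate.

Step 12
Reactants: 20 (S)-5-methyl-2-(2-methylprop-1-en-1-yl)hex-5-en-1-ol
Product: 21 (S)-5-(iodomethyl)-2,7-dimethylocta-1,6-diene
Conditions: PPh3, I2, imidazole, CH2Cl2, 0 °C to rt
Reagents that add atoms: iodine (SMILES: II)
Why: Appel-type iodination converts the primary alcohol into the iodide by SN2 at the CH2 group, so the neighbouring stereocentre is not involved.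

Step 13
Reactants: 13 (2S,3S,10R)-5-hydroxy-6-iodo-2,3-dimethyl-10-phenyl-2,3,9,10-tetrahydro-4H,8H-pyrano[2,3-f]chromene-4,8-dione; 21 (S)-5-(iodomethyl)-2,7-dimethylocta-1,6-diene
Product: 23 (2S,3S,10R)-5-hydroxy-2,3-dimethyl-6-[(2R)-5-methyl-2-(2-methylprop-1-en-1-yl)hex-5-en-1-yl]-10-phenyl-2,3,9,10-tetrahydro-4H,8H-pyrano[2,3-f]chromene-4,8-dione, via alkylzinc iodide 22 (not isolated)
Conditions: 21, Zn dust, LiCl, THF, 40 °C; then 13 (pre-treated with NaH, THF, 0 °C), Pd(OAc)2 (5 mol%), SPhos (10 mol%), THF, 25 to 50 °C; NH4Cl (aq)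
Reagents that add atoms: none
Why: Negishi cross-coupling: zinc insertion gives the primary alkylzinc iodide, which is transferred to the di-ortho-oxygenated aryl iodide (its phenol masked as the sodium phenoxide) with Pd(OAc)2 and the bulky biaryl phosphine SPhos that speeds reductive elimination over β-hydride elimination, without touching any stereocentre.

Step 14
Reactants: 23 (2S,3S,10R)-5-hydroxy-2,3-dimethyl-6-[(2R)-5-methyl-2-(2-methylprop-1-en-1-yl)hex-5-en-1-yl]-10-phenyl-2,3,9,10-tetrahydro-4H,8H-pyrano[2,3-f]chromene-4,8-dione; 24 prenyl bromide (1-bromo-3-methylbut-2-ene)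
Product: 26 (3R)-3-[(2S,3S,6S)-4-hydroxy-2,3-dimethyl-6-(3-methylbut-2-en-1-yl)-6-[(2R)-5-methyl-2-(2-methylprop-1-en-1-yl)hex-5-en-1-yl]-5,7-dioxo-2,3,6,7-tetrahydro-5H-chromen-8-yl]-3-phenylpropanoic acid (target), via seco acid 25 (not isolated)
Conditions: LiOH (4 equiv), THF/H2O, 0 °C; then 24 (1.5 equiv), 0 °C to rt; HCl (aq); preparative HPLC
Reagents that add atoms: lithium hydroxide (SMILES: [Li+].[OH-])
Why: Saponification of the aryl lactone frees the carboxylate and the 7-phenoxide, and dearomative C-alkylation of this acylphloroglucinol-type polyanion by prenyl bromide at C-6 (flanked by two oxygens and carrying the smaller primary substituent) creates the quaternary centre of ring A; the nearest stereocentres are too far away to bias the face, so the (6S) target is separated from its (6R) epimer by preparative HPLC.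

**Compound list**

1 | ethyl (R)-3-hydroxybutanoate | CCOC(=O)C[C@@H](C)O | starting material
2 | ethyl (2R,3R)-3-hydroxy-2-methylbutanoate | CCOC(=O)[C@H](C)[C@@H](C)O | intermediate
3 | phloroglucinol (benzene-1,3,5-triol) | Oc1cc(O)cc(O)c1 | starting material
4 | ethyl (2R,3S)-3-(3,5-dihydroxyphenoxy)-2-methylbutanoate | CCOC(=O)[C@H](C)[C@H](C)Oc1cc(O)cc(O)c1 | intermediate
5 | (2R,3S)-3-(3,5-dihydroxyphenoxy)-2-methylbutanoic acid | OC(=O)[C@H](C)[C@H](C)Oc1cc(O)cc(O)c1 | intermediate
6 | (2S,3R)-5,7-dihydroxy-2,3-dimethylchroman-4-one (cis-chromanone, formed in situ) | O=C1[C@H](C)[C@H](C)Oc2cc(O)cc(O)c12 | intermediate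
7 | (2S,3S)-5,7-dihydroxy-2,3-dimethylchroman-4-one (trans) | O=C1[C@@H](C)[C@H](C)Oc2cc(O)cc(O)c12 | intermediate
8 | (2S,3S)-5,7-dihydroxy-6-iodo-2,3-dimethylchroman-4-one | O=C1[C@@H](C)[C@H](C)Oc2cc(O)c(I)c(O)c12 | intermediate
9 | benzaldehyde | O=Cc1ccccc1 | starting material
10 | ethyl vinyl ether (ethoxyethene) | C=COCC | starting material
11 | (2S,3S)-8-benzylidene-5-hydroxy-6-iodo-2,3-dimethyl-2,3-dihydro-4H-chromene-4,7(8H)-dione (ortho-quinone methide, formed in situ) | O=C1[C@@H](C)[C@H](C)OC2=C1C(O)=C(I)C(=O)C2=Cc1ccccc1 | intermediate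
12 | (2S,3S)-8-ethoxy-5-hydroxy-6-iodo-2,3-dimethyl-10-phenyl-2,3,9,10-tetrahydro-4H,8H-pyrano[2,3-f]chromen-4-one (ring C: O-7, CH(OEt), CH2, CH(Ph); C-8/C-10 stereoisomer mixture) | CCOC1CC(c2ccccc2)c3c(O1)c(I)c(O)c4C(=O)[C@@H](C)[C@H](C)Oc34 | intermediate
13 | (2S,3S,10R)-5-hydroxy-6-iodo-2,3-dimethyl-10-phenyl-2,3,9,10-tetrahydro-4H,8H-pyrano[2,3-f]chromene-4,8-dione (ring C lactone: O-7, C(=O), CH2, CH(Ph)) | O=C1C[C@H](c2ccccc2)c3c(O1)c(I)c(O)c4C(=O)[C@@H](C)[C@H](C)Oc34 | intermediate
14 | (R)-4-hydroxydihydrofuran-2(3H)-one ((R)-3-hydroxy-γ-butyrolactone) | O=C1C[C@@H](O)CO1 | starting material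
15 | 4-iodo-2-methylbut-1-ene | C=C(C)CCI | starting material
16 | (3R,4R)-4-hydroxy-3-(3-methylbut-3-en-1-yl)dihydrofuran-2(3H)-one (trans) | O=C1[C@H](CCC(C)=C)[C@@H](O)CO1 | intermediate
17 | (3R,4R)-3-(3-methylbut-3-en-1-yl)tetrahydrofuran-2,4-diol (lactol, both anomers) | OC1[C@H](CCC(C)=C)[C@@H](O)CO1 | intermediate
18 | (2R,3S)-5-methyl-3-(3-methylbut-3-en-1-yl)hex-4-ene-1,2-diol | CC(C)=C[C@H](CCC(C)=C)[C@@H](O)CO | intermediate
19 | (S)-5-methyl-2-(2-methylprop-1-en-1-yl)hex-5-enal (formed in situ) | CC(C)=C[C@H](CCC(C)=C)C=O | intermediate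
20 | (S)-5-methyl-2-(2-methylprop-1-en-1-yl)hex-5-en-1-ol | CC(C)=C[C@H](CCC(C)=C)CO | intermediate
21 | (S)-5-(iodomethyl)-2,7-dimethylocta-1,6-diene | CC(C)=C[C@H](CCC(C)=C)CI | intermediate
22 | [(2S)-5-methyl-2-(2-methylprop-1-en-1-yl)hex-5-en-1-yl]zinc iodide (formed in situ) | CC(C)=C[C@H](CCC(C)=C)C[Zn]I | intermediate
23 | (2S,3S,10R)-5-hydroxy-2,3-dimethyl-6-[(2R)-5-methyl-2-(2-methylprop-1-en-1-yl)hex-5-en-1-yl]-10-phenyl-2,3,9,10-tetrahydro-4H,8H-pyrano[2,3-f]chromene-4,8-dione | O=C1C[C@H](c2ccccc2)c3c(O1)c(C[C@H](C=C(C)C)CCC(C)=C)c(O)c4C(=O)[C@@H](C)[C@H](C)Oc34 | intermediate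
24 | prenyl bromide (1-bromo-3-methylbut-2-ene) | CC(C)=CCBr | starting material
25 | (3R)-3-{(2S,3S)-5,7-dihydroxy-2,3-dimethyl-6-[(2R)-5-methyl-2-(2-methylprop-1-en-1-yl)hex-5-en-1-yl]-4-oxochroman-8-yl}-3-phenylpropanoic acid (seco acid, formed in situ as its lithium salt) | OC(=O)C[C@H](c1ccccc1)c2c(O)c(C[C@H](C=C(C)C)CCC(C)=C)c(O)c3C(=O)[C@@H](C)[C@H](C)Oc23 | intermediate
26 | (3R)-3-[(2S,3S,6S)-4-hydroxy-2,3-dimethyl-6-(3-methylbut-2-en-1-yl)-6-[(2R)-5-methyl-2-(2-methylprop-1-en-1-yl)hex-5-en-1-yl]-5,7-dioxo-2,3,6,7-tetrahydro-5H-chromen-8-yl]-3-phenylpropanoic acid (CNP0155375.2) | C=C(C)CC[C@@H](C=C(C)C)C[C@@]1(CC=C(C)C)C(=O)C2=C(O)[C@@H](C)[C@H](C)OC2=C([C@H](CC(=O)O)c2ccccc2)C1=O | target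

**Step count and risks**

Total step count: 14. Longest linear sequence: 9 steps (steps 1 to 7, 13 and 14, from 1); the chain branch runs 7 steps (steps 8 to 14, from 14).

The three steps most likely to fail:

Step 5 (regiochemistry of the iodination). Attack at C-8 or bis-iodination may compete with C-6. The fallback sets out from 7 and uses a blocking group so that only the chelated 5-OH directs. The unchelated 7-OH is silylated (t-BuMe2SiCl, imidazole, DMF) to (2S,3S)-7-(tert-butyldimethylsilyloxy)-5-hydroxy-2,3-dimethylchroman-4-one F1. N-Iodosuccinimide then iodinates ortho to the one free phenol to give (2S,3S)-7-(tert-butyldimethylsilyloxy)-5-hydroxy-6-iodo-2,3-dimethylchroman-4-one F2. Desilylation with n-Bu4NF comes back to the route at 8.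

Step 6 (three-component cycloaddition). The ortho-quinone methide may form slowly from this deactivated iodophenol or be trapped by a second phenol. The fallback sets out from 8 and replaces the cycloaddition by a polar Michael addition/lactonization. 8 is heated (pyridine, 90 °C) with 5-benzylidene-2,2-dimethyl-1,3-dioxane-4,6-dione F3, made from benzaldehyde and Meldrum's acid. C-8 adds to the alkylidene to give 5-{[(2S,3S)-5,7-dihydroxy-6-iodo-2,3-dimethyl-4-oxochroman-8-yl](phenyl)methyl}-2,2-dimethyl-1,3-dioxane-4,6-dione F4, which lactonizes onto O-7 with loss of acetone and CO2. This comes back to the route at 13 after separation of the C-10 epimers, so step 7 is not needed.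

Step 14 (dearomative prenylation). O-alkylation, attack at C-8 or low conversion may dominate, and the two C-6 epimers must be separated. The fallback sets out from 23 and changes from SN2 alkylation to a π-allyl pathway. The lactone is opened with NaOMe/MeOH to methyl (3R)-3-{(2S,3S)-5,7-dihydroxy-2,3-dimethyl-6-[(2R)-5-methyl-2-(2-methylprop-1-en-1-yl)hex-5-en-1-yl]-4-oxochroman-8-yl}-3-phenylpropanoate F5. Tsuji–Trost dearomative allylation (Pd(PPh3)4, zerovalent palladium, tert-butyl 3-methylbut-2-en-1-yl carbonate, THF) has the soft ring enolate attack the less hindered allyl terminus and gives the methyl ester of the target F6. Saponification (LiOH, THF/H2O) and HPLC come back to the route at 26.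

**Further compounds**

F1 | step 5 | (2S,3S)-7-(tert-butyldimethylsilyloxy)-5-hydroxy-2,3-dimethylchroman-4-one | O=C1[C@@H](C)[C@H](C)Oc2cc(O[Si](C)(C)C(C)(C)C)cc(O)c12
F2 | step 5 | (2S,3S)-7-(tert-butyldimethylsilyloxy)-5-hydroxy-6-iodo-2,3-dimethylchroman-4-one | O=C1[C@@H](C)[C@H](C)Oc2cc(O[Si](C)(C)C(C)(C)C)c(I)c(O)c12
F3 | step 6 | 5-benzylidene-2,2-dimethyl-1,3-dioxane-4,6-dione | CC1(C)OC(=O)C(=Cc2ccccc2)C(=O)O1
F4 | step 6 | 5-{[(2S,3S)-5,7-dihydroxy-6-iodo-2,3-dimethyl-4-oxochroman-8-yl](phenyl)methyl}-2,2-dimethyl-1,3-dioxane-4,6-dione (both benzylic epimers) | CC1(C)OC(=O)C(C(c2ccccc2)c3c(O)c(I)c(O)c4C(=O)[C@@H](C)[C@H](C)Oc34)C(=O)O1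
F5 | step 14 | methyl (3R)-3-{(2S,3S)-5,7-dihydroxy-2,3-dimethyl-6-[(2R)-5-methyl-2-(2-methylprop-1-en-1-yl)hex-5-en-1-yl]-4-oxochroman-8-yl}-3-phenylpropanoate | COC(=O)C[C@H](c1ccccc1)c2c(O)c(C[C@H](C=C(C)C)CCC(C)=C)c(O)c3C(=O)[C@@H](C)[C@H](C)Oc23
F6 | step 14 | methyl (3R)-3-[(2S,3S,6S)-4-hydroxy-2,3-dimethyl-6-(3-methylbut-2-en-1-yl)-6-[(2R)-5-methyl-2-(2-methylprop-1-en-1-yl)hex-5-en-1-yl]-5,7-dioxo-2,3,6,7-tetrahydro-5H-chromen-8-yl]-3-phenylpropanoate | C=C(C)CC[C@@H](C=C(C)C)C[C@@]1(CC=C(C)C)C(=O)C2=C(O)[C@@H](C)[C@H](C)OC2=C([C@H](CC(=O)OC)c2ccccc2)C1=O
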